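**Assumption:** the target SMILES has no stereocentres and no stereogenic double bond, so the compound is achiral and no enantiocontrol is needed. The only stereo-elements in the route (a racemic carbinol and an E-enaminone) are erased before the end.

## Retrosynthetic overview

1. Remove three MOM ethers last. Disconnect the isoflavone at C3–C1′ and O1–C2: an o-hydroxyaryl enaminone (A ring) plus a 6-bromo-2,2-dimethyl-2H-chromene (B ring), joined by a Pd-catalysed C–H arylation/annulation that closes the pyranone ring last.
2. A ring from hydroquinone: two MOM-directed ortho-metalations install the future O1 (as OBn, so it is distinguishable from the C5/C8 oxygens) and then the acetyl group between OBn and OMOM.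
3. Side chain by iodination para to OBn, Sonogashira coupling with 2-methylbut-3-yn-2-ol, and one hydrogenation that also removes the benzyl group.
4. B ring from resorcinol: bromination, Friedel–Crafts/oxa-Michael chromanone formation (Br fixed at C6), then reduction and dehydration to the chromene.
5. Ring order: B-ring pyran (chromanone, then chromene) in its own branch; isoflavone pyranone ring formed in the fragment union.

## Route

### Fragment A (enaminone)

**Step 1**
Reactants: 1, hydroquinone
Product: 2, 1,4-bis(methoxymethoxy)benzene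
Conditions: NaH, MOMCl, DMF, 0 °C to rt
Reagents that add atoms: chloromethyl methyl ether, COCCl
Why: Williamson-type O-alkylation of both phenoxides (MOM protection) gives a diether whose OMOM groups serve as directed-metalation groups later.

**Step 2**
Reactants: 2, 1,4-bis(methoxymethoxy)benzene
Product: 3, 2,5-bis(methoxymethoxy)phenol
Conditions: n-BuLi (1.1 equiv), TMEDA, THF, 0 °C; B(OMe)3, −78 °C to rt; then 30% H2O2, aq NaOH, 0 °C
Reagents that add atoms: hydrogen peroxide, OO (supplies the new phenolic oxygen; boron is not retained)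
Why: MOM-directed ortho-lithiation (all four ring C–H are equivalent, so one product), borylation and oxidative C–B to C–O conversion give the phenol.

**Step 3**
Reactants: 3, 2,5-bis(methoxymethoxy)phenol
Product: 4, 2-(benzyloxy)-1,4-bis(methoxymethoxy)benzene
Conditions: BnBr, K2CO3, DMF, rt
Reagents that add atoms: benzyl bromide, BrCc1ccccc1
Why: Williamson benzylation marks this oxygen (future ring O1) as different from the two MOM-protected hydroquinone oxygens, which fixes the later cyclisation regiochemistry.

**Step 4**
Reactants: 4, 2-(benzyloxy)-1,4-bis(methoxymethoxy)benzene; 5, N-methoxy-N-methylacetamide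
Product: 6, 1-[2-(benzyloxy)-3,6-bis(methoxymethoxy)phenyl]ethan-1-one
Conditions: n-BuLi (1.2 equiv), THF, −78 to −10 °C; then 5, −78 °C to rt
Reagents that add atoms: none
Why: Directed ortho-metalation takes place at the C–H flanked by OBn and OMOM (cooperative direction, as in 1,2,4-trialkoxybenzenes), and Weinreb-amide acylation stops at the ketone.

**Step 5**
Reactants: 6, 1-[2-(benzyloxy)-3,6-bis(methoxymethoxy)phenyl]ethan-1-one
Product: 7, 1-[2-(benzyloxy)-5-iodo-3,6-bis(methoxymethoxy)phenyl]ethan-1-one
Conditions: NIS (1.1 equiv), MeCN, 0 °C to rt, dark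
Reagents that add atoms: N-iodosuccinimide, O=C1CCC(=O)N1I
Why: Electrophilic aromatic iodination goes to the only C–H that is para to OBn and ortho to OMOM; the other free position is para to the acetyl group and deactivated.

**Step 6**
Reactants: 7, 1-[2-(benzyloxy)-5-iodo-3,6-bis(methoxymethoxy)phenyl]ethan-1-one; 8, 2-methylbut-3-yn-2-ol
Product: 9, 1-[2-(benzyloxy)-5-(3-hydroxy-3-methylbut-1-yn-1-yl)-3,6-bis(methoxymethoxy)phenyl]ethan-1-one
Conditions: Pd(PPh3)2Cl2 (3 mol %), CuI (5 mol %), Et3N/THF, 50 °C
Reagents that add atoms: none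
Why: Sonogashira coupling of an aryl iodide with a terminal alkyne tolerates the ketone, MOM ethers and free tertiary alcohol.

**Step 7**
Reactants: 9, 1-[2-(benzyloxy)-5-(3-hydroxy-3-methylbut-1-yn-1-yl)-3,6-bis(methoxymethoxy)phenyl]ethan-1-one
Product: 10, 1-[2-hydroxy-5-(3-hydroxy-3-methylbutyl)-3,6-bis(methoxymethoxy)phenyl]ethan-1-one
Conditions: H2 (1 atm), 10% Pd/C, EtOAc/EtOH, rt
Reagents that add atoms: none
Why: Catalytic hydrogenation saturates the alkyne and hydrogenolyses the benzyl ether in one operation, while the hindered, hydrogen-bonded aryl ketone and the MOM ethers are not reduced under these mild conditions.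

**Step 8**
Reactants: 10, 1-[2-hydroxy-5-(3-hydroxy-3-methylbutyl)-3,6-bis(methoxymethoxy)phenyl]ethan-1-one; 11, N,N-dimethylformamide dimethyl acetal
Product: 12, (E)-3-(dimethylamino)-1-[2-hydroxy-5-(3-hydroxy-3-methylbutyl)-3,6-bis(methoxymethoxy)phenyl]prop-2-en-1-one
Conditions: 11 (3 equiv), toluene, 90 °C
Reagents that add atoms: none
Why: Aminomethylenation of the methyl ketone gives the thermodynamically favoured E push–pull enaminone, the standard chromone precursor; only the former OBn oxygen is free to cyclise later.

### Fragment B (bromochromene)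

**Step 9**
Reactants: 13, resorcinol
Product: 14, 4-bromobenzene-1,3-diol
Conditions: NBS (1.0 equiv), MeCN, −20 to 0 °C
Reagents that add atoms: N-bromosuccinimide, O=C1CCC(=O)N1Br
Why: Electrophilic monobromination occurs at C4, para to one OH and ortho to the other.

**Step 10**
Reactants: 14, 4-bromobenzene-1,3-diol; 15, 3-methylbut-2-enoic acid
Product: 16, 6-bromo-7-hydroxy-2,2-dimethylchroman-4-one
Conditions: MeSO3H/P2O5 (Eaton's reagent), 70 °C
Reagents that add atoms: none
Why: Friedel–Crafts acylation at the only unhindered position ortho/para to both hydroxyls, then intramolecular oxa-Michael addition, gives the linear chromanone with Br fixed at C6.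

**Step 11**
Reactants: 16, 6-bromo-7-hydroxy-2,2-dimethylchroman-4-one
Product: 17, 6-bromo-7-(methoxymethoxy)-2,2-dimethylchroman-4-one
Conditions: MOMCl, i-Pr2NEt, CH2Cl2, 0 °C to rt
Reagents that add atoms: chloromethyl methyl ether, COCCl
Why: O-alkylation of the acidic para-acyl phenol (MOM protection) masks the phenol for the Pd step.

**Step 12**
Reactants: 17, 6-bromo-7-(methoxymethoxy)-2,2-dimethylchroman-4-one
Product: 18, 6-bromo-7-(methoxymethoxy)-2,2-dimethylchroman-4-ol (racemic)
Conditions: NaBH4, MeOH/THF, 0 °C to rt
Reagents that add atoms: none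
Why: Hydride reduction of the aryl ketone gives the carbinol as a racemate, which is acceptable because this stereocentre is destroyed in step 13.

**Step 13**
Reactants: 18, 6-bromo-7-(methoxymethoxy)-2,2-dimethylchroman-4-ol
Product: 19, 6-bromo-7-(methoxymethoxy)-2,2-dimethyl-2H-chromene
Conditions: MsCl, Et3N, CH2Cl2, 0 °C to reflux
Reagents that add atoms: none
Why: Mesylation of the electron-rich benzylic alcohol and base-mediated elimination give the conjugated 2H-chromene without acid, so the MOM ether survives.

### Fragment union and end game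

**Step 14**
Reactants: 12, (E)-3-(dimethylamino)-1-[2-hydroxy-5-(3-hydroxy-3-methylbutyl)-3,6-bis(methoxymethoxy)phenyl]prop-2-en-1-one; 19, 6-bromo-7-(methoxymethoxy)-2,2-dimethyl-2H-chromene (1.3 equiv)
Product: 20, 6-(3-hydroxy-3-methylbutyl)-5,8-bis(methoxymethoxy)-3-[7-(methoxymethoxy)-2,2-dimethyl-2H-chromen-6-yl]-4H-chromen-4-one
Conditions: Pd(OAc)2 (5 mol %), PCy3·HBF4 (10 mol %), Cs2CO3 (2.5 equiv), PivOH (30 mol %), DMF, 100 °C; then AcOH, 50 °C
Reagents that add atoms: none
Why: Proposed new method: after oxidative addition of Pd(0) into the aryl bromide, the caesium phenoxide of 12 binds Pd and delivers it to the enaminone α-C–H through a six-membered oxapalladacycle (carbonate/pivalate-assisted metalation at the most nucleophilic vinylic carbon), C–C reductive elimination gives the α-aryl enaminone, and acid then drives 6-endo O-cyclisation with loss of Me2NH to the isoflavone; the closest known reactions are hydroxyl-directed Pd-catalysed C–H arylation of 2-arylphenols and salicylaldehydes with aryl halides, Pd-catalysed α-C–H arylation of cyclic enaminones, and the electrophile-triggered domino annulation of o-hydroxyaryl enaminones to 3-substituted chromones.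

**Step 15**
Reactants: 20, 6-(3-hydroxy-3-methylbutyl)-5,8-bis(methoxymethoxy)-3-[7-(methoxymethoxy)-2,2-dimethyl-2H-chromen-6-yl]-4H-chromen-4-one
Product: 21, 5,8-dihydroxy-6-(3-hydroxy-3-methylbutyl)-3-(7-hydroxy-2,2-dimethyl-2H-chromen-6-yl)-4H-chromen-4-one
Conditions: 3 M aq HCl, MeOH/THF, 40 °C
Reagents that add atoms: none
Why: Mild acid-catalysed acetal hydrolysis removes the three aryl MOM ethers; the temperature is kept low so the 2,2-dimethylchromene and the tertiary alcohol are not hydrated, cyclised or solvolysed.

## Compound list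

1 | hydroquinone | Oc1ccc(O)cc1 | starting material
2 | 1,4-bis(methoxymethoxy)benzene | COCOc1ccc(OCOC)cc1 | intermediate
3 | 2,5-bis(methoxymethoxy)phenol | COCOc1ccc(OCOC)c(O)c1 | intermediate
4 | 2-(benzyloxy)-1,4-bis(methoxymethoxy)benzene | COCOc1ccc(OCOC)c(OCc2ccccc2)c1 | intermediate
5 | N-methoxy-N-methylacetamide | CC(=O)N(C)OC | starting material
6 | 1-[2-(benzyloxy)-3,6-bis(methoxymethoxy)phenyl]ethan-1-one | CC(=O)c1c(OCc2ccccc2)c(OCOC)ccc1OCOC | intermediate
7 | 1-[2-(benzyloxy)-5-iodo-3,6-bis(methoxymethoxy)phenyl]ethan-1-one | CC(=O)c1c(OCc2ccccc2)c(OCOC)cc(I)c1OCOC | intermediate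
8 | 2-methylbut-3-yn-2-ol | CC(C)(O)C#C | starting material
9 | 1-[2-(benzyloxy)-5-(3-hydroxy-3-methylbut-1-yn-1-yl)-3,6-bis(methoxymethoxy)phenyl]ethan-1-one | CC(=O)c1c(OCc2ccccc2)c(OCOC)cc(C#CC(C)(C)O)c1OCOC | intermediate
10 | 1-[2-hydroxy-5-(3-hydroxy-3-methylbutyl)-3,6-bis(methoxymethoxy)phenyl]ethan-1-one | CC(=O)c1c(O)c(OCOC)cc(CCC(C)(C)O)c1OCOC | intermediate
11 | N,N-dimethylformamide dimethyl acetal | COC(OC)N(C)C | starting material
12 | (E)-3-(dimethylamino)-1-[2-hydroxy-5-(3-hydroxy-3-methylbutyl)-3,6-bis(methoxymethoxy)phenyl]prop-2-en-1-one | CN(C)/C=C/C(=O)c1c(O)c(OCOC)cc(CCC(C)(C)O)c1OCOC | intermediate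
13 | resorcinol | Oc1cccc(O)c1 | starting material
14 | 4-bromobenzene-1,3-diol | Oc1ccc(Br)c(O)c1 | intermediate
15 | 3-methylbut-2-enoic acid | CC(C)=CC(=O)O | starting material
16 | 6-bromo-7-hydroxy-2,2-dimethylchroman-4-one | CC1(C)CC(=O)c2cc(Br)c(O)cc2O1 | intermediate
17 | 6-bromo-7-(methoxymethoxy)-2,2-dimethylchroman-4-one | COCOc1cc2OC(C)(C)CC(=O)c2cc1Br | intermediate
18 | 6-bromo-7-(methoxymethoxy)-2,2-dimethylchroman-4-ol (racemic) | COCOc1cc2OC(C)(C)CC(O)c2cc1Br | intermediate
19 | 6-bromo-7-(methoxymethoxy)-2,2-dimethyl-2H-chromene | COCOc1cc2OC(C)(C)C=Cc2cc1Br | intermediate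
20 | 6-(3-hydroxy-3-methylbutyl)-5,8-bis(methoxymethoxy)-3-[7-(methoxymethoxy)-2,2-dimethyl-2H-chromen-6-yl]-4H-chromen-4-one | COCOc1cc2OC(C)(C)C=Cc2cc1-c1coc2c(OCOC)cc(CCC(C)(C)O)c(OCOC)c2c1=O | intermediate
21 | 5,8-dihydroxy-6-(3-hydroxy-3-methylbutyl)-3-(7-hydroxy-2,2-dimethyl-2H-chromen-6-yl)-4H-chromen-4-one | CC(C)(O)CCc1cc(O)c2occ(-c3cc4c(cc3O)OC(C)(C)C=C4)c(=O)c2c1O | target

## Summary

- **Total step count:** 15
- **Longest linear sequence:** 10 (steps 1–8, then 14 and 15); the second branch is steps 9–13.

**Three steps most likely to fail**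

1. **Step 14 (proposed new arylative annulation).** Risks are arylation at the wrong enaminone carbon (flavone-type product), phenoxide O-arylation, or simple cyclisation of 12 to the unarylated chromone. Fallback with known chemistry: cyclise 12 with I2/pyridine in CHCl3 to the 3-iodochromone, convert 19 into its pinacol boronate (B2pin2, Pd(dppf)Cl2, KOAc), and join them by Suzuki–Miyaura coupling (Pd(PPh3)4, Na2CO3, DME/H2O) to reach 20.
2. **Step 4 (directed metalation/acylation next to the benzyl ether).** Risks are benzylic deprotonation, lithiation at the wrong site, or enolisation of the Weinreb amide by the hindered aryllithium. Fallback: drop the benzyl ether. Lithiate 2 and quench with acetaldehyde; let the benzylic alkoxide and the neighbouring OMOM direct a second lithiation; then B(OMe)3/H2O2 and MnO2 oxidation give 2-hydroxy-3,6-bis(methoxymethoxy)acetophenone. Iodinate this para to the free OH and continue through Sonogashira coupling, hydrogenation and enaminone formation.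
3. **Step 15 (acidic removal of three MOM groups).** Risks are hydration or oligomerisation of the chromene, and cyclisation or solvolysis of the tertiary alcohol. Fallback: change the protecting-group plan by using SEM ethers in place of MOM in steps 1 and 11 (they also direct metalation), so the final unmasking is fluoride-mediated (TBAF, DMPU, 80 °C) and no acid is used at the end.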